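**Target:** 19, (R)-7-hydroxy-5-methoxy-2-phenyl-8-(piperidin-2-yl)-4H-chromen-4-one, by Grignard addition to an aryl tert-butanesulfinyl imine. The route has 10 steps, and none of it has been tested experimentally.

## Analysis of the target

- The target 19 is a flavone: ring A is the benzo ring (C4a, C5 to C8, C8a), ring C the pyranone (O1, C2, C3, C4), and ring B the unsubstituted phenyl on C2.
- Ring A carries OMe on C5, a free OH on C7 and a piperidin-2-yl group on C8, between C7 and C8a.
- The only stereocentre is piperidine C2. It is benzylic, bears the nitrogen and is R (N > aryl > C3 > H). With no second stereocentre to relate it to, it must be set under absolute control.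
- Sensitive features are the secondary amine next to a free phenol (oxidisable, zwitterionic) and the benzylic C–N bond, which lies ortho and para to oxygen donors and could ionise to a quinone methide under forcing acid or base, with loss of configuration.
- The difficulty is to place a configured, nitrogen-bearing carbon on the most crowded position of a fully substituted, electron-rich ring, and to end with 5-OMe and 7-OH differentiated.
- The strategy rests on one feature. Without ring C, ring A has a mirror plane through C8 and C5: O1 and O7 are two equivalent phenols, and C4a and C6 two equivalent CH positions.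
- Piperidine C2 is then the carbonyl carbon of a symmetric 4-methoxy-2,6-dioxygenated benzaldehyde, and piperidine C3 to C6 is a four-carbon nucleophile.

## Retrosynthetic reasoning

**19 from 18.** The last bond cut is the carbamate N–C(O) bond. The nitrogen is carried as its tert-butyl carbamate through halogenation and the palladium step, because a free secondary amine would be N-halogenated and would capture the acylpalladium intermediate. Acid removes the carbamate without touching the flavone.

**18 from 15 and 16.** Ring C is cut at O1–C2, C3–C4 and C4–C4a, giving iodophenol 15, alkyne 16 and a one-carbon carbonyl unit. Cutting here and not inside ring A keeps ring A as a purchasable arene and puts C2, C3 and ring B into one commercial alkyne. The forward reaction must form two C–C bonds and one C–O bond in one pot, through ynone 17, and must close the six-membered pyranone, not the five-membered aurone.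

**15 from 14.** The C4a–I bond is cut. In 14 the two free ring positions are related by the mirror plane, so either one gives the same iodide, and whichever hydroxyl later closes ring C, the other becomes the 7-OH. The 5-OMe/7-OH differentiation therefore costs nothing; the only demand is to stop after one iodine.

**14 from 12.** This is a change of protecting groups. The sulfinyl group and both MOM ethers are acid-labile and leave together to give ammonium salt 13, which is re-protected on nitrogen only. The carbamate is chosen because it survives iodination and the basic palladium step, which the sulfinyl group would not.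

**12 from 10.** The N–C6 bond is cut. The sulfinamide nitrogen is already in place and acidic enough to be deprotonated, so a primary sulfonate (11) is displaced in a 6-exo-tet closure. Cutting here places the ring closure after the stereocentre is set, and at a carbon remote from it.

**10 from 8.** The C6–O bond is cut back to a terminal alkene. The alkene is inert in the organometallic step and delivers the primary alcohol by anti-Markovnikov hydration.

**8 from 6 and 7.** The C2–C3 bond is cut. This is the only C–C bond formed at the stereocentre, and it makes piperidine C2 the carbon of an imine whose nitrogen carries a removable chiral sulfinyl group. Reagent 7 supplies C3 to C6 in one piece. The forward reaction must add to one face of a hindered, electron-rich C=N bond.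

**6 from 4 and 5; 4 from 2; 2 from 1.** The C=N bond is cut to aldehyde 4 and sulfinamide 5. The formyl carbon is cut from the ring position between the two MOM ethers, which is where lithiation of 2 is directed (aryllithium 3). The MOM ethers serve twice, as phenol protection and as directing groups, and 2 comes from 1 in one step.

## Alternatives that were turned down

**Alternative 1: ring A built last by Dieckmann closure of a pyranone.**
- Disconnection: ring A is cut at C5–C6, leading to A1, methyl 2-{1-[(R)-1-(tert-butoxycarbonyl)piperidin-2-yl]-2-oxopropyl}-4-oxo-6-phenyl-4H-pyran-3-carboxylate. A1 already contains ring C, ring B and the piperidine.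
- Forward key step: two equivalents of a lithium amide base make the dianion of A1. Its terminal methyl enolate attacks the neighbouring ester, and tautomerisation gives the 5,7-dihydroxyflavone A2, tert-butyl (R)-2-(5,7-dihydroxy-4-oxo-2-phenyl-4H-chromen-8-yl)piperidine-1-carboxylate.
- For it: it mimics polyketide folding, needs no substitution chemistry on an arene and no late palladium step. On these points it is stronger than the chosen route.
- Against it:
  - A2 has two free phenols. The 5-OH is hydrogen-bonded to the C4 carbonyl and is the less reactive one, so the required 5-O-methyl/7-OH pattern needs protection, methylation and deprotection.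
  - In A1 the piperidine nitrogen is β to the side-chain ketone. The first deprotonation makes an enolate that can expel the carbamate nitrogen (E1cB) and re-add it, which would racemise C2.
  - Making A1 as a single enantiomer is a multi-step problem of its own.
- Comparison: the chosen route buys ring A with its methyl ether in place and sets C2 on a carbon with no neighbouring carbonyl.

**Alternative 2: transaminase-triggered piperidine closure.**
- Disconnection: both N–C bonds are cut, leading to the chloroketone A3, 5-chloro-1-[4-methoxy-2,6-bis(methoxymethoxy)phenyl]pentan-1-one. A3 could come from aryllithium 3 and a 5-chloropentanoyl electrophile.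
- Forward key step: an (R)-selective amine transaminase with an amine donor turns the ketone into the R amine, which displaces the chloride to give A4, (R)-2-[4-methoxy-2,6-bis(methoxymethoxy)phenyl]piperidine.
- For it: it is catalytic in chirality, forms N–C2, the stereocentre and N–C6 in one operation, and would be about four steps shorter. On step economy it is stronger than the chosen route.
- Against it: the carbonyl of A3 is flanked by two ortho alkoxy groups and carries a four-carbon chain, so both binding pockets of the enzyme are loaded at once. Whether any available enzyme accepts it cannot be argued from structure and would need screening or enzyme engineering.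
- Comparison: the chosen route spends a stoichiometric auxiliary, but its stereochemistry follows a transition-state model, the auxiliary exists in both enantiomeric forms, and the diastereomers formed can be separated.

**Alternative 3: piperidine closed at C4=C5 by ring-closing metathesis.**
- Disconnection: the ring is cut at C4=C5, leading to the diene A5, tert-butyl (R)-allyl{1-[2,6-bis(benzyloxy)-4-methoxyphenyl]but-3-enyl}carbamate.
- Forward key step: a ruthenium alkylidene metathesis catalyst joins the two alkenes with loss of the two terminal methylene carbons to give A6, tert-butyl (R)-2-[2,6-bis(benzyloxy)-4-methoxyphenyl]-3,6-dihydro-2H-pyridine-1-carboxylate.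
- For it: the ring closure itself is very reliable, allyl additions to sulfinyl imines are usually highly selective, and one hydrogenation would saturate the ring and remove the benzyl ethers. On reliability of ring closure it is at least as strong as the chosen route.
- Against it:
  - The stereocentre of A5 still has to come from an auxiliary-controlled addition to an imine of the same aldehyde type, so the metathesis removes none of the stereochemical uncertainty.
  - It adds N-allylation, a protecting-group change and a hydrogenation in which the electron-rich benzylic C–N bond is itself at risk.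
  - Benzyl ethers direct the lithiation that makes the aldehyde less well than MOM ethers.
- Comparison: the chosen route brings C3 to C6 in one reagent and closes the ring by a simple N-alkylation, with no precious metal before the final annulation.

Key step: step 4

Assumption: 7 is used as a solution in diethyl ether, so that the addition runs in CH2Cl2 with little coordinating solvent, and 19 is isolated as the free base.

## Route

Step 1
Reactants: 1 5-methoxyresorcinol
Product: 2 1-methoxy-3,5-bis(methoxymethoxy)benzene
Conditions: MOMCl, iPr2NEt, CH2Cl2, 0 °C → rt
Reagents that add atoms: chloromethyl methyl ether, COCCl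
Why: O-alkylation of both phenols (Williamson-type acetal formation); the MOM ethers protect the phenols and are the directing groups for step 2.

Step 2
Reactants: 2 1-methoxy-3,5-bis(methoxymethoxy)benzene
Product: 4 4-methoxy-2,6-bis(methoxymethoxy)benzaldehyde, via aryllithium 3 (not isolated)
Conditions: n-BuLi, THF, 0 °C; DMF, 0 °C → rt; H2O
Reagents that add atoms: N,N-dimethylformamide, CN(C)C=O
Why: Directed ortho-metalation followed by formylation; the position between the two MOM ethers is flanked by two chelating directing groups and should be lithiated in preference to the positions next to the methoxy group.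

Step 3
Reactants: 4 4-methoxy-2,6-bis(methoxymethoxy)benzaldehyde; 5 (S)-tert-butanesulfinamide
Product: 6 (S,E)-N-[4-methoxy-2,6-bis(methoxymethoxy)benzylidene]-2-methylpropane-2-sulfinamide
Conditions: Ti(OEt)4, THF, 65 °C
Reagents that add atoms: none
Why: Lewis-acid-mediated imine condensation in which Ti(OEt)4 activates the hindered, electron-rich aldehyde and takes up the water; aldimines of this class form as the E isomers.

Step 4
Reactants: 6 (S,E)-N-[4-methoxy-2,6-bis(methoxymethoxy)benzylidene]-2-methylpropane-2-sulfinamide; 7 but-3-enylmagnesium bromide
Product: 8 (S)-N-{(R)-1-[4-methoxy-2,6-bis(methoxymethoxy)phenyl]pent-4-enyl}-2-methylpropane-2-sulfinamide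
Conditions: 7 (2.5 equiv, Et2O solution), CH2Cl2, −78 → −40 °C; aq NH4Cl
Reagents that add atoms: none
Why: This is the 1,2-addition of a Grignard reagent to an N-tert-butanesulfinyl aldimine, and the closest known reaction class is the addition of primary alkylmagnesium halides to aryl sulfinyl aldimines in CH2Cl2. Magnesium binds the sulfinyl oxygen and passes the butenyl group to the imine carbon through a six-membered chair in which the tert-butyl group is equatorial and the aryl group of the E imine points outward. With S configuration at sulfur this chair exposes the Re face of the imine carbon (N > aryl > H), so the C2–C3 bond should form with R configuration at the future piperidine C2; the sulfur stereocentre is the only controlling element. No ring is closed; one C–C bond and one stereocentre are formed. The step needs facial selectivity and clean 1,2-addition rather than β-hydride reduction or no reaction at a doubly ortho-substituted, electron-rich imine, and the non-coordinating solvent, the low temperature and the excess of 7 are meant to secure both. The two ortho MOM ethers are the weak point, because a chelate of magnesium between the imine nitrogen and a MOM oxygen would bypass the sulfinyl-bound chair and could invert the facial sense, so the configuration of 8 has to be assigned before the route goes on. The diastereomers of 8 are sulfinamides that should be separable, which allows the minor one to be removed.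

Step 5
Reactants: 8 (S)-N-{(R)-1-[4-methoxy-2,6-bis(methoxymethoxy)phenyl]pent-4-enyl}-2-methylpropane-2-sulfinamide
Product: 10 (S)-N-{(R)-5-hydroxy-1-[4-methoxy-2,6-bis(methoxymethoxy)phenyl]pentyl}-2-methylpropane-2-sulfinamide, via B-alkyl-9-BBN adduct 9 (not isolated)
Conditions: 9-BBN, THF, 0 °C → rt; aq NaOH, H2O2, 0 °C
Reagents that add atoms: hydrogen peroxide, OO
Why: Hydroboration–oxidation; the bulky borane puts boron on the terminal carbon and oxidation with retention gives the primary alcohol, while cold alkaline peroxide for a short time should leave the sulfinamide untouched.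

Step 6
Reactants: 10 (S)-N-{(R)-5-hydroxy-1-[4-methoxy-2,6-bis(methoxymethoxy)phenyl]pentyl}-2-methylpropane-2-sulfinamide
Product: 12 (R)-1-[(S)-tert-butylsulfinyl]-2-[4-methoxy-2,6-bis(methoxymethoxy)phenyl]piperidine, via mesylate 11 (not isolated)
Conditions: MsCl, Et3N, CH2Cl2, 0 °C; NaH, THF, 0 °C → rt
Reagents that add atoms: none
Why: Sulfonylation of the primary alcohol, then intramolecular N-alkylation of the deprotonated sulfinamide (6-exo-tet SN2), a known closure of N-sulfinyl amino sulfonates to 2-substituted piperidines; the stereocentre is not involved.

Step 7
Reactants: 12 (R)-1-[(S)-tert-butylsulfinyl]-2-[4-methoxy-2,6-bis(methoxymethoxy)phenyl]piperidine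
Product: 14 tert-butyl (R)-2-(2,6-dihydroxy-4-methoxyphenyl)piperidine-1-carboxylate, via piperidinium chloride 13 (not isolated)
Conditions: HCl (3 M), MeOH, rt → 40 °C; evaporate; Boc2O, NaHCO3, THF–H2O, rt
Reagents that add atoms: di-tert-butyl dicarbonate, CC(C)(C)OC(=O)OC(=O)OC(C)(C)C
Why: Acid methanolysis cleaves the N–S bond and both MOM acetals, with methanol trapping the fragments, and the amine stays protonated until it is acylated chemoselectively on nitrogen under bicarbonate (carbamate formation); any aryl carbonate formed would be cleaved by K2CO3 in MeOH.

Step 8
Reactants: 14 tert-butyl (R)-2-(2,6-dihydroxy-4-methoxyphenyl)piperidine-1-carboxylate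
Product: 15 tert-butyl (R)-2-(2,6-dihydroxy-3-iodo-4-methoxyphenyl)piperidine-1-carboxylate
Conditions: I2 (1.0 equiv), NaHCO3, THF–H2O, 0 °C
Reagents that add atoms: iodine, II
Why: Electrophilic aromatic iodination; the two free ring positions are equivalent by symmetry and each is ortho or para to three oxygen donors, so there is no regiochemical question, and one equivalent of iodine at 0 °C under bicarbonate, conditions known to give mono-iodides of phloroglucinol-type phenols, should limit the second substitution.

Step 9
Reactants: 15 tert-butyl (R)-2-(2,6-dihydroxy-3-iodo-4-methoxyphenyl)piperidine-1-carboxylate; 16 phenylacetylene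
Product: 18 tert-butyl (R)-2-(7-hydroxy-5-methoxy-4-oxo-2-phenyl-4H-chromen-8-yl)piperidine-1-carboxylate, via ynone 17 (not isolated)
Conditions: PdCl2(PPh3)2 (5 mol%), CO (1 atm), Et2NH, DMF, 50 °C
Reagents that add atoms: carbon monoxide, [C-]#[O+]
Why: Carbonylative Sonogashira coupling followed by amine-mediated cyclisation, the known one-pot flavone synthesis from o-iodophenols, terminal alkynes and CO: zerovalent palladium formed from the divalent precatalyst inserts into the C–I bond, CO insertion and coupling with the acetylide give ynone 17, and reversible addition of Et2NH to the ynone steers the ortho phenol to the six-membered pyranone and away from the aurone. Only the hydroxyl ortho to the acyl group can cyclise; the other becomes the 7-OH.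

Step 10
Reactants: 18 tert-butyl (R)-2-(7-hydroxy-5-methoxy-4-oxo-2-phenyl-4H-chromen-8-yl)piperidine-1-carboxylate
Product: 19 (R)-7-hydroxy-5-methoxy-2-phenyl-8-(piperidin-2-yl)-4H-chromen-4-one
Conditions: CF3CO2H, CH2Cl2, 0 °C → rt; aq NaHCO3
Reagents that add atoms: none
Why: Acidolysis of the tert-butyl carbamate through the tert-butyl cation and decarboxylation; the flavone, the methyl ether and the protonated benzylic amine are stable to cold CF3CO2H.

## Compound list

1 | 5-methoxyresorcinol (5-methoxybenzene-1,3-diol) | COc1cc(O)cc(O)c1 | starting material
2 | 1-methoxy-3,5-bis(methoxymethoxy)benzene | COCOc1cc(OC)cc(OCOC)c1 | intermediate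
3 | [4-methoxy-2,6-bis(methoxymethoxy)phenyl]lithium | [Li]c1c(OCOC)cc(OC)cc1OCOC | intermediate
4 | 4-methoxy-2,6-bis(methoxymethoxy)benzaldehyde | O=Cc1c(OCOC)cc(OC)cc1OCOC | intermediate
5 | (S)-tert-butanesulfinamide | CC(C)(C)[S@](=O)N | starting material
6 | (S,E)-N-[4-methoxy-2,6-bis(methoxymethoxy)benzylidene]-2-methylpropane-2-sulfinamide | CC(C)(C)[S@](=O)/N=C/c1c(OCOC)cc(OC)cc1OCOC | intermediate
7 | but-3-enylmagnesium bromide | C=CCC[Mg]Br | starting material
8 | (S)-N-{(R)-1-[4-methoxy-2,6-bis(methoxymethoxy)phenyl]pent-4-enyl}-2-methylpropane-2-sulfinamide | CC(C)(C)[S@](=O)N[C@H](CCC=C)c1c(OCOC)cc(OC)cc1OCOC | intermediate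
9 | (S)-N-{(R)-5-(9-borabicyclo[3.3.1]nonan-9-yl)-1-[4-methoxy-2,6-bis(methoxymethoxy)phenyl]pentyl}-2-methylpropane-2-sulfinamide | CC(C)(C)[S@](=O)N[C@H](CCCCB1C2CCCC1CCC2)c1c(OCOC)cc(OC)cc1OCOC | intermediate
10 | (S)-N-{(R)-5-hydroxy-1-[4-methoxy-2,6-bis(methoxymethoxy)phenyl]pentyl}-2-methylpropane-2-sulfinamide | CC(C)(C)[S@](=O)N[C@H](CCCCO)c1c(OCOC)cc(OC)cc1OCOC | intermediate
11 | (R)-5-{[(S)-tert-butylsulfinyl]amino}-5-[4-methoxy-2,6-bis(methoxymethoxy)phenyl]pentyl methanesulfonate | CC(C)(C)[S@](=O)N[C@H](CCCCOS(C)(=O)=O)c1c(OCOC)cc(OC)cc1OCOC | intermediate
12 | (R)-1-[(S)-tert-butylsulfinyl]-2-[4-methoxy-2,6-bis(methoxymethoxy)phenyl]piperidine | CC(C)(C)[S@](=O)N1CCCC[C@@H]1c1c(OCOC)cc(OC)cc1OCOC | intermediate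
13 | (R)-2-(2,6-dihydroxy-4-methoxyphenyl)piperidinium chloride | COc1cc(O)c([C@H]2CCCC[NH2+]2)c(O)c1.[Cl-] | intermediate
14 | tert-butyl (R)-2-(2,6-dihydroxy-4-methoxyphenyl)piperidine-1-carboxylate | COc1cc(O)c([C@H]2CCCCN2C(=O)OC(C)(C)C)c(O)c1 | intermediate
15 | tert-butyl (R)-2-(2,6-dihydroxy-3-iodo-4-methoxyphenyl)piperidine-1-carboxylate | COc1cc(O)c([C@H]2CCCCN2C(=O)OC(C)(C)C)c(O)c1I | intermediate
16 | phenylacetylene | C#Cc1ccccc1 | starting material
17 | tert-butyl (R)-2-[2,6-dihydroxy-4-methoxy-3-(3-phenylprop-2-ynoyl)phenyl]piperidine-1-carboxylate | COc1cc(O)c([C@H]2CCCCN2C(=O)OC(C)(C)C)c(O)c1C(=O)C#Cc1ccccc1 | intermediate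
18 | tert-butyl (R)-2-(7-hydroxy-5-methoxy-4-oxo-2-phenyl-4H-chromen-8-yl)piperidine-1-carboxylate | COc1cc(O)c([C@H]2CCCCN2C(=O)OC(C)(C)C)c2oc(-c3ccccc3)cc(=O)c12 | intermediate
19 | (R)-7-hydroxy-5-methoxy-2-phenyl-8-(piperidin-2-yl)-4H-chromen-4-one | COc1cc(O)c([C@H]2CCCCN2)c2oc(-c3ccccc3)cc(=O)c12 | target

## Step count and least certain steps

Total step count: 10. Longest linear sequence: 10 steps, from 1 to 19.

**Step 4 (key step).**
- What may go wrong: poor or inverted facial selectivity, because magnesium can be chelated between the imine nitrogen and an ortho MOM oxygen instead of the sulfinyl oxygen. Slow addition or β-hydride reduction at the doubly ortho-substituted, electron-rich imine is the second concern.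
- Fallback: the polarity of the bond construction is reversed. It sets out from 2 and 5 and comes back at 8. Pent-4-enal is condensed with 5 (CuSO4, CH2Cl2) to give (S,E)-N-(pent-4-enylidene)-2-methylpropane-2-sulfinamide F1. Aryllithium 3, made from 2 as in step 2, is added to F1 in THF at −78 °C, so that the aryl–C2 bond is formed instead of C2–C3. The electrophile then has no ortho chelating groups, and the lithium of 3 is already coordinated internally by its MOM oxygens. An open transition state is therefore expected, which for the S-configured imine again leads to the R carbon, i.e. to 8. This assignment would have to be confirmed in the same way as for the main route.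

**Step 9.**
- What may go wrong: closure in the 5-exo sense to the aurone, direct coupling without CO insertion, capture of the acylpalladium species by Et2NH, or slow oxidative addition at an iodide flanked by two oxygen substituents on an electron-rich ring.
- Fallback: ring C is built by the classical chalcone route without CO. It sets out from 15 and comes back at 18. Stille coupling of 15 with tributyl(1-ethoxyvinyl)stannane (PdCl2(PPh3)2, dioxane, 90 °C) gives tert-butyl (R)-2-[3-(1-ethoxyvinyl)-2,6-dihydroxy-4-methoxyphenyl]piperidine-1-carboxylate F2. Dilute aqueous HCl in the work-up hydrolyses it to tert-butyl (R)-2-(3-acetyl-2,6-dihydroxy-4-methoxyphenyl)piperidine-1-carboxylate F3. Claisen–Schmidt condensation with benzaldehyde (KOH, EtOH) gives tert-butyl (R)-2-{2,6-dihydroxy-4-methoxy-3-[(E)-3-phenylprop-2-enoyl]phenyl}piperidine-1-carboxylate F4. Oxidative cyclisation with catalytic iodine in DMSO at 110 °C closes the pyranone to 18.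

**Step 7.**
- What may go wrong: alkylation of the very electron-rich ring, or N,O-acetal formation, by the methoxymethyl cation set free from the MOM groups. Partial loss of configuration by acid-induced ionisation of the benzylic C–N bond on prolonged warming is also possible.
- Fallback: the two cleavages are separated and the cation is trapped irreversibly. It sets out from 12 and comes back at 14. Two equivalents of HCl (dioxane solution) in MeOH at 0 °C remove only the sulfinyl group and give (R)-2-[4-methoxy-2,6-bis(methoxymethoxy)phenyl]piperidine F5, which is identical in structure with A4. Boc2O and Et3N convert it into tert-butyl (R)-2-[4-methoxy-2,6-bis(methoxymethoxy)phenyl]piperidine-1-carboxylate F6. The aryl MOM ethers are then removed with ZnBr2 and propane-1-thiol in CH2Cl2 at 0 °C, where the thiol captures the methoxymethyl unit, to give 14.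

**Step 5.**
- What may go wrong: oxidation at sulfur of the sulfinamide by the peroxide, or incomplete hydroboration because the borane is held by the sulfinamide and the MOM oxygens.
- Fallback: the leaving group is carried in the nucleophile, so no oxidation is needed. It sets out from 6 and comes back at 12. 4-Chlorobutylmagnesium bromide F7, made from 1-bromo-4-chlorobutane and magnesium, is added to 6 under the conditions of step 4. This is the same disconnection and gives (S)-N-{(R)-5-chloro-1-[4-methoxy-2,6-bis(methoxymethoxy)phenyl]pentyl}-2-methylpropane-2-sulfinamide F8. NaH in THF then closes the ring by displacement of chloride to give 12.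

## Further compounds

F1 | step 4 | (S,E)-N-(pent-4-enylidene)-2-methylpropane-2-sulfinamide | CC(C)(C)[S@](=O)/N=C/CCC=C
F2 | step 9 | tert-butyl (R)-2-[3-(1-ethoxyvinyl)-2,6-dihydroxy-4-methoxyphenyl]piperidine-1-carboxylate | CCOC(=C)c1c(OC)cc(O)c([C@H]2CCCCN2C(=O)OC(C)(C)C)c1O
F3 | step 9 | tert-butyl (R)-2-(3-acetyl-2,6-dihydroxy-4-methoxyphenyl)piperidine-1-carboxylate | CC(=O)c1c(OC)cc(O)c([C@H]2CCCCN2C(=O)OC(C)(C)C)c1O
F4 | step 9 | tert-butyl (R)-2-{2,6-dihydroxy-4-methoxy-3-[(E)-3-phenylprop-2-enoyl]phenyl}piperidine-1-carboxylate | O=C(/C=C/c1ccccc1)c1c(OC)cc(O)c([C@H]2CCCCN2C(=O)OC(C)(C)C)c1O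
F5 | step 7 | (R)-2-[4-methoxy-2,6-bis(methoxymethoxy)phenyl]piperidine | COCOc1cc(OC)cc(OCOC)c1[C@H]2CCCCN2
F6 | step 7 | tert-butyl (R)-2-[4-methoxy-2,6-bis(methoxymethoxy)phenyl]piperidine-1-carboxylate | COCOc1cc(OC)cc(OCOC)c1[C@H]2CCCCN2C(=O)OC(C)(C)C
F7 | step 5 | 4-chlorobutylmagnesium bromide | ClCCCC[Mg]Br
F8 | step 5 | (S)-N-{(R)-5-chloro-1-[4-methoxy-2,6-bis(methoxymethoxy)phenyl]pentyl}-2-methylpropane-2-sulfinamide | CC(C)(C)[S@](=O)N[C@H](CCCCCl)c1c(OCOC)cc(OC)cc1OCOC
A1 | alternative 1 | methyl 2-{1-[(R)-1-(tert-butoxycarbonyl)piperidin-2-yl]-2-oxopropyl}-4-oxo-6-phenyl-4H-pyran-3-carboxylate | COC(=O)c1c(C(C(C)=O)[C@H]2CCCCN2C(=O)OC(C)(C)C)oc(-c2ccccc2)cc1=O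
A2 | alternative 1 | tert-butyl (R)-2-(5,7-dihydroxy-4-oxo-2-phenyl-4H-chromen-8-yl)piperidine-1-carboxylate | Oc1cc(O)c([C@H]2CCCCN2C(=O)OC(C)(C)C)c2oc(-c3ccccc3)cc(=O)c12
A3 | alternative 2 | 5-chloro-1-[4-methoxy-2,6-bis(methoxymethoxy)phenyl]pentan-1-one | COCOc1cc(OC)cc(OCOC)c1C(=O)CCCCCl
A4 | alternative 2 | (R)-2-[4-methoxy-2,6-bis(methoxymethoxy)phenyl]piperidine | COCOc1cc(OC)cc(OCOC)c1[C@H]2CCCCN2
A5 | alternative 3 | tert-butyl (R)-allyl{1-[2,6-bis(benzyloxy)-4-methoxyphenyl]but-3-enyl}carbamate | COc1cc(OCc2ccccc2)c([C@@H](CC=C)N(CC=C)C(=O)OC(C)(C)C)c(OCc2ccccc2)c1
A6 | alternative 3 | tert-butyl (R)-2-[2,6-bis(benzyloxy)-4-methoxyphenyl]-3,6-dihydro-2H-pyridine-1-carboxylate | COc1cc(OCc2ccccc2)c([C@H]2CC=CCN2C(=O)OC(C)(C)C)c(OCc2ccccc2)c1
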